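**Assumption:** the SMILES is taken literally. All six stereocentres are S, so both aryl groups sit endo (axial) on the cis-fused furofuran and the dihydrobenzofuran is 2,3-cis. Abbreviations: TIPS = triisopropylsilyl; Ar = 3-methoxy-4-(triisopropylsilyloxy)phenyl.

## Retrosynthetic overview

1. Target 26 ⇐ desilylation of 25 ⇐ hydride reduction (convex face) of hemiketal 24 ⇐ aryllithium from bromo-dihydrobenzofuran 22 + endo-aryl furofuranone 13. Tetrahydrofuran ring B is formed last.
2. 13 ⇐ ring expansion of cyclopropane-fused lactone 11: formal CH2O insertion into the C1–C6 bond with inversion at the benzylic carbon, giving tetrahydrofuran ring A. 11 ⇐ asymmetric intramolecular cyclopropanation of cinnamyl diazoacetate 10.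
3. 22 ⇐ cis-selective, enantioselective carbenoid C–H insertion of aryldiazoacetate 20 (dihydrobenzofuran ring) ⇐ aryl iodide 18 + ethyl diazoacetate; 18 ⇐ phenol 14 + benzyl alcohol 17.
4. All three arenes ⇐ 4-bromo-2-methoxyphenol 3 ⇐ catechol 1. The remaining carbons come from methyl acrylate, bromoacetyl bromide, 1,3,5-trioxane, paraformaldehyde and ethyl diazoacetate.
5. Ring order: cyclopropane and lactone together (step 7) → ring A by ring expansion (step 8); dihydrobenzofuran separately (step 13); ring B by lactone → hemiketal → reduction (steps 15–16).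

## Route

Step 1
Reactants: 1 catechol
Product: 2 guaiacol (2-methoxyphenol)
Conditions: MeI (1.0 equiv), Li2CO3, DMF, 55 °C
Reagents that add atoms: iodomethane, CI
Why: Williamson O-methylation in which the weak carbonate base forms only the monophenoxide, so the mono-ether dominates; no stereocentre.

Step 2
Reactants: 2 guaiacol
Product: 3 4-bromo-2-methoxyphenol
Conditions: NBS (1.0 equiv), MeCN, 0 °C
Reagents that add atoms: N-bromosuccinimide, O=C1CCC(=O)N1Br
Why: Electrophilic aromatic bromination goes para to the free hydroxyl, the stronger director.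

Step 3
Reactants: 3 4-bromo-2-methoxyphenol
Product: 4 (4-bromo-2-methoxyphenoxy)triisopropylsilane
Conditions: TIPSCl, imidazole, DMF, rt
Reagents that add atoms: triisopropylsilyl chloride, CC(C)[Si](Cl)(C(C)C)C(C)C
Why: Standard phenol silylation; the bulky silyl ether survives organolithiums, hydrides, amine bases and Lewis acids used later.

Step 4
Reactants: 4 (4-bromo-2-methoxyphenoxy)triisopropylsilane; 5 methyl acrylate
Product: 6 methyl (E)-3-Ar-prop-2-enoate
Conditions: Pd(OAc)2 (2 mol%), P(o-tol)3 (6 mol%), Et3N, DMF, 100 °C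
Reagents that add atoms: none
Why: Mizoroki–Heck reaction; syn insertion and syn β-hydride elimination give the E alkene only.

Step 5
Reactants: 6 methyl (E)-3-Ar-prop-2-enoate
Product: 7 (E)-3-Ar-prop-2-en-1-ol
Conditions: i-Bu2AlH (2.2 equiv), CH2Cl2, −78 °C; aq. potassium sodium tartrate
Reagents that add atoms: none
Why: 1,2-reduction of the enoate by the aluminium hydride leaves the E alkene and the aryl silyl ether untouched.

Step 6
Reactants: 7 (E)-3-Ar-prop-2-en-1-ol; 8 bromoacetyl bromide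
Product: 10 (E)-3-Ar-prop-2-enyl diazoacetate, via bromoacetate 9 (not isolated)
Conditions: BrCH2COBr, NaHCO3, MeCN, 0 °C; then TsNHNHTs, DBU, THF, 0 °C
Reagents that add atoms: N,N'-ditosylhydrazine, Cc1ccc(cc1)S(=O)(=O)NNS(=O)(=O)c1ccc(C)cc1
Why: O-acylation, then N-alkylation of the ditosylhydrazine by the bromoacetate and double sulfinate elimination gives the diazoacetate under mild base.

Step 7
Reactants: 10 (E)-3-Ar-prop-2-enyl diazoacetate
Product: 11 (1R,5S,6S)-6-Ar-3-oxabicyclo[3.1.0]hexan-2-one (aryl exo)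
Conditions: Rh2(4S-MPPIM)4 (dirhodium tetrakis[methyl (4S)-2-oxo-1-(3-phenylpropanoyl)imidazolidine-4-carboxylate], 1 mol%), CH2Cl2, reflux, slow addition over 10 h
Reagents that add atoms: none
Why: Intramolecular carbenoid cyclopropanation is stereospecific (E alkene gives exo aryl), and the chiral carboxamidate catalyst sets C1, C5 and C6 together; the S-configured catalyst is expected to give the (1R,5S,6S) series by analogy with simple trans-cinnamyl diazoacetates, otherwise the mirror-image catalyst is used.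

Step 8
Reactants: 11 (1R,5S,6S)-6-Ar-3-oxabicyclo[3.1.0]hexan-2-one; 12 1,3,5-trioxane
Product: 13 (1S,5S,6S)-6-Ar-3,7-dioxabicyclo[3.3.0]octan-2-one (aryl endo, cis-fused)
Conditions: Sc(OTf)3 (10 mol%), 1,3,5-trioxane (2 equiv), 4 Å MS, CH2Cl2, −20 °C → rt
Reagents that add atoms: none
Why: Proposed new method: Lewis-acid-catalysed stereoinvertive ring expansion of a lactone-fused, mono-acceptor aryl cyclopropane by formal insertion of formaldehyde, in which Sc(OTf)3 on the lactone carbonyl polarises the C1–C6 bond (held parallel to the C=O π* by the ring fusion), an acetal or formaldehyde oxygen attacks the benzylic carbon anti to the breaking bond (inversion turns the exo aryl of 11 into the endo aryl of 13, setting C6), and the scandium enolate closes on the resulting O-alkyl oxocarbenium ion to give the only possible cis fusion at C1; the closest known reaction is the Sn(OTf)2-catalysed annulation of aldehydes with aryl cyclopropane-1,1-diesters, which goes with inversion at the donor carbon.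

Step 9
Reactants: 3 4-bromo-2-methoxyphenol
Product: 14 4-bromo-2-iodo-6-methoxyphenol
Conditions: I2, NaHCO3, THF–H2O, rt
Reagents that add atoms: iodine, I-I
Why: Electrophilic iodination of the phenoxide goes to the only free ortho position because para is blocked by bromine.

Step 10
Reactants: 4 (4-bromo-2-methoxyphenoxy)triisopropylsilane; 15 paraformaldehyde
Product: 17 Ar-methanol, via aryllithium 16 (not isolated)
Conditions: n-BuLi, THF, −78 °C; then (CH2O)n, −78 °C → rt; H2O
Reagents that add atoms: none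
Why: Bromine–lithium exchange followed by addition of the aryllithium to formaldehyde gives the benzylic alcohol in one flask.

Step 11
Reactants: 14 4-bromo-2-iodo-6-methoxyphenol; 17 Ar-methanol
Product: 18 5-bromo-1-iodo-3-methoxy-2-(Ar-methoxy)benzene
Conditions: PPh3, DIAD, THF, 0 °C → rt
Reagents that add atoms: none
Why: Mitsunobu etherification of an acidic, hindered phenol with a primary benzylic alcohol avoids making a labile electron-rich benzyl halide.

Step 12
Reactants: 18 5-bromo-1-iodo-3-methoxy-2-(Ar-methoxy)benzene; 19 ethyl diazoacetate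
Product: 20 ethyl 2-[5-bromo-3-methoxy-2-(Ar-methoxy)phenyl]-2-diazoacetate
Conditions: Pd(PPh3)4 (5 mol%), Ag2CO3 (0.5 equiv), Et3N, toluene, rt
Reagents that add atoms: none
Why: Palladium-catalysed cross-coupling of an aryl iodide with the diazoacetate C–H (diazo group retained); zerovalent palladium inserts into C–I, not C–Br, at room temperature.

Step 13
Reactants: 20 ethyl 2-[5-bromo-3-methoxy-2-(Ar-methoxy)phenyl]-2-diazoacetate
Product: 21 ethyl (2S,3R)-5-bromo-7-methoxy-2-Ar-2,3-dihydro-1-benzofuran-3-carboxylate (2,3-cis)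
Conditions: Rh2(R-PTTL)4 (dirhodium tetrakis[(R)-N-phthaloyl-tert-leucinate], 1 mol%), toluene, −60 °C
Reagents that add atoms: none
Why: Intramolecular 1,5 carbenoid C–H insertion into the benzylic ether C–H closes the dihydrobenzofuran and the chiral carboxylate catalyst sets C2 and C3 together as the kinetic cis isomer; the R-configured catalyst is expected to give this (2S,3R) series by analogy with closely related 5-bromoaryl diazoacetates, otherwise the mirror-image catalyst is used.

Step 14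
Reactants: 21 ethyl (2S,3R)-5-bromo-7-methoxy-2-Ar-2,3-dihydro-1-benzofuran-3-carboxylate
Product: 22 [(2S,3S)-5-bromo-7-methoxy-2-Ar-2,3-dihydro-1-benzofuran-3-yl]methanol (2,3-cis)
Conditions: i-Bu2AlH (2.5 equiv), CH2Cl2, −78 °C; aq. potassium sodium tartrate
Reagents that add atoms: none
Why: Low-temperature hydride reduction of the ester removes the epimerisable α-proton problem before any base is used; the descriptor at C3 changes from R to S only because the priorities change.

Step 15
Reactants: 22 [(2S,3S)-5-bromo-7-methoxy-2-Ar-2,3-dihydro-1-benzofuran-3-yl]methanol; 13 (1S,5S,6S)-6-Ar-3,7-dioxabicyclo[3.3.0]octan-2-one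
Product: 24 hemiketal (2-hydroxy-2-aryl-3,7-dioxabicyclo[3.3.0]octane), via aryllithium alkoxide 23 (not isolated)
Conditions: n-BuLi (2.1 equiv), THF, −78 °C; then 13, −78 °C; H2O
Reagents that add atoms: none
Why: Deprotonation of the hydroxyl, bromine–lithium exchange and 1,2-addition of the aryllithium to the γ-lactone stop at the lithium hemiketal at −78 °C; the hemiketal carbon equilibrates and is fixed in the next step.

Step 16
Reactants: 24 hemiketal
Product: 25 bis-TIPS ether of the target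
Conditions: Et3SiH (3 equiv), BF3·OEt2 (2 equiv), CH2Cl2, −78 °C; Et3N then aq. NaHCO3 at −78 °C
Reagents that add atoms: none
Why: Ionic hydrogenation in which BF3 ionises the hemiketal to the bicyclic aryl oxocarbenium ion and the silane delivers hydride to its convex face, so the new hydrogen is exo and the dihydrobenzofuranyl group endo (C2 of the bicycle set as S); low temperature protects the acid-sensitive endo-aryl and cis-dihydrobenzofuran centres.

Step 17
Reactants: 25 bis-TIPS ether of the target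
Product: 26 target
Conditions: Bu4NF (2.5 equiv), THF, 0 °C
Reagents that add atoms: none
Why: Fluoride cleavage of the two aryl silyl ethers under non-acidic conditions leaves all six stereocentres untouched.

## Compound list

1 | catechol (benzene-1,2-diol) | Oc1ccccc1O | starting material
2 | guaiacol (2-methoxyphenol) | COc1ccccc1O | intermediate
3 | 4-bromo-2-methoxyphenol | COc1cc(Br)ccc1O | intermediate
4 | (4-bromo-2-methoxyphenoxy)triisopropylsilane | COc1cc(Br)ccc1O[Si](C(C)C)(C(C)C)C(C)C | intermediate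
5 | methyl acrylate | C=CC(=O)OC | starting material
6 | methyl (E)-3-[3-methoxy-4-(triisopropylsilyloxy)phenyl]prop-2-enoate | COC(=O)/C=C/c1ccc(O[Si](C(C)C)(C(C)C)C(C)C)c(OC)c1 | intermediate
7 | (E)-3-[3-methoxy-4-(triisopropylsilyloxy)phenyl]prop-2-en-1-ol | OC/C=C/c1ccc(O[Si](C(C)C)(C(C)C)C(C)C)c(OC)c1 | intermediate
8 | bromoacetyl bromide | BrCC(Br)=O | starting material
9 | (E)-3-[3-methoxy-4-(triisopropylsilyloxy)phenyl]prop-2-enyl bromoacetate | BrCC(=O)OC/C=C/c1ccc(O[Si](C(C)C)(C(C)C)C(C)C)c(OC)c1 | intermediate (not isolated)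
10 | (E)-3-[3-methoxy-4-(triisopropylsilyloxy)phenyl]prop-2-enyl diazoacetate | [N-]=[N+]=CC(=O)OC/C=C/c1ccc(O[Si](C(C)C)(C(C)C)C(C)C)c(OC)c1 | intermediate
11 | (1R,5S,6S)-6-[3-methoxy-4-(triisopropylsilyloxy)phenyl]-3-oxabicyclo[3.1.0]hexan-2-one (aryl exo) | O=C1OC[C@H]2[C@H](c3ccc(O[Si](C(C)C)(C(C)C)C(C)C)c(OC)c3)[C@@H]12 | intermediate
12 | 1,3,5-trioxane | C1OCOCO1 | starting material
13 | (1S,5S,6S)-6-[3-methoxy-4-(triisopropylsilyloxy)phenyl]-3,7-dioxabicyclo[3.3.0]octan-2-one (aryl endo, cis-fused) | COc1cc([C@H]2OC[C@@H]3[C@H]2COC3=O)ccc1O[Si](C(C)C)(C(C)C)C(C)C | intermediate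
14 | 4-bromo-2-iodo-6-methoxyphenol | COc1cc(Br)cc(I)c1O | intermediate
15 | paraformaldehyde (formaldehyde unit) | C=O | starting material
16 | [3-methoxy-4-(triisopropylsilyloxy)phenyl]lithium | [Li]c1ccc(O[Si](C(C)C)(C(C)C)C(C)C)c(OC)c1 | intermediate (not isolated)
17 | [3-methoxy-4-(triisopropylsilyloxy)phenyl]methanol | OCc1ccc(O[Si](C(C)C)(C(C)C)C(C)C)c(OC)c1 | intermediate
18 | 5-bromo-1-iodo-3-methoxy-2-{[3-methoxy-4-(triisopropylsilyloxy)phenyl]methoxy}benzene | COc1cc(Br)cc(I)c1OCc1ccc(O[Si](C(C)C)(C(C)C)C(C)C)c(OC)c1 | intermediate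
19 | ethyl diazoacetate | CCOC(=O)C=[N+]=[N-] | starting material
20 | ethyl 2-(5-bromo-3-methoxy-2-{[3-methoxy-4-(triisopropylsilyloxy)phenyl]methoxy}phenyl)-2-diazoacetate | CCOC(=O)C(=[N+]=[N-])c1cc(Br)cc(OC)c1OCc1ccc(O[Si](C(C)C)(C(C)C)C(C)C)c(OC)c1 | intermediate
21 | ethyl (2S,3R)-5-bromo-7-methoxy-2-[3-methoxy-4-(triisopropylsilyloxy)phenyl]-2,3-dihydro-1-benzofuran-3-carboxylate (2,3-cis) | Brc1cc(OC)c2c(c1)[C@@H](C(=O)OCC)[C@@H](c1ccc(O[Si](C(C)C)(C(C)C)C(C)C)c(OC)c1)O2 | intermediate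
22 | [(2S,3S)-5-bromo-7-methoxy-2-[3-methoxy-4-(triisopropylsilyloxy)phenyl]-2,3-dihydro-1-benzofuran-3-yl]methanol (2,3-cis) | Brc1cc(OC)c2c(c1)[C@@H](CO)[C@@H](c1ccc(O[Si](C(C)C)(C(C)C)C(C)C)c(OC)c1)O2 | intermediate
23 | 5-lithio lithium alkoxide of 22 | [Li]c1cc(OC)c2c(c1)[C@@H](CO[Li])[C@@H](c1ccc(O[Si](C(C)C)(C(C)C)C(C)C)c(OC)c1)O2 | intermediate (not isolated)
24 | (1S,5S,6S)-2-hydroxy-2-{(2S,3S)-3-(hydroxymethyl)-7-methoxy-2-[3-methoxy-4-(triisopropylsilyloxy)phenyl]-2,3-dihydro-1-benzofuran-5-yl}-6-[3-methoxy-4-(triisopropylsilyloxy)phenyl]-3,7-dioxabicyclo[3.3.0]octane (hemiketal; C2 epimers in equilibrium with the open hydroxy ketone) | COc1cc([C@H]2OC[C@@H]3[C@H]2COC3(O)c2cc(OC)c3c(c2)[C@@H](CO)[C@@H](c2ccc(O[Si](C(C)C)(C(C)C)C(C)C)c(OC)c2)O3)ccc1O[Si](C(C)C)(C(C)C)C(C)C | intermediate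
25 | [(2S,3S)-7-methoxy-2-[3-methoxy-4-(triisopropylsilyloxy)phenyl]-5-{(1S,2S,5S,6S)-6-[3-methoxy-4-(triisopropylsilyloxy)phenyl]-3,7-dioxabicyclo[3.3.0]octan-2-yl}-2,3-dihydro-1-benzofuran-3-yl]methanol | COc1cc([C@H]2OC[C@@H]3[C@H]2CO[C@@H]3c2cc(OC)c3c(c2)[C@@H](CO)[C@@H](c2ccc(O[Si](C(C)C)(C(C)C)C(C)C)c(OC)c2)O3)ccc1O[Si](C(C)C)(C(C)C)C(C)C | intermediate
26 | 4-[(1S,2S,5S,6S)-6-[(2S,3S)-2-(4-hydroxy-3-methoxyphenyl)-3-(hydroxymethyl)-7-methoxy-2,3-dihydro-1-benzofuran-5-yl]-3,7-dioxabicyclo[3.3.0]octan-2-yl]-2-methoxyphenol (CNP0303197.1) | COc1cc([C@H]2OC[C@@H]3[C@H]2CO[C@@H]3c2cc(OC)c3c(c2)[C@@H](CO)[C@@H](c2ccc(O)c(OC)c2)O3)ccc1O | target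

## Step count and risks

Total steps: 17. Longest linear sequence: 11 (steps 1, 2, 3, 10, 11, 12, 13, 14, 15, 16, 17; the branch through steps 4–8 is equally long).

**Step 8 (the proposed ring expansion).** The mono-acceptor cyclopropane may not open, or it may open through a free benzylic cation and lose the inversion that gives the endo aryl. The fallback uses only known chemistry, sets out from 4 and 22, bypasses 13, 24 and 25, and comes back at 26.

- Bromide 4 is lithiated (n-BuLi) and formylated with DMF to 3-methoxy-4-(triisopropylsilyloxy)benzaldehyde F1.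
- Darzens condensation of F1 with methyl 4-bromocrotonate (LiN(SiMe3)2, THF, −78 °C) gives the vinyl epoxide methyl (E)-3-{3-[3-methoxy-4-(triisopropylsilyloxy)phenyl]oxiran-2-yl}prop-2-enoate F2.
- Flash vacuum pyrolysis rearranges F2 through the carbonyl ylide to racemic methyl cis-2-[3-methoxy-4-(triisopropylsilyloxy)phenyl]-2,3-dihydrofuran-3-carboxylate F3.
- i-Bu2AlH reduction and preparative chiral HPLC give {(2S,3S)-2-[3-methoxy-4-(triisopropylsilyloxy)phenyl]-2,3-dihydrofuran-3-yl}methanol F4.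
- In parallel, alcohol 22 is silylated (TBSCl, imidazole) to its tert-butyldimethylsilyl ether F5, lithiated and formylated (n-BuLi; DMF) to the 5-carbaldehyde F6, and converted (HC(OMe)3, pyridinium tosylate, MeOH) into the dimethyl acetal F7.
- TMSOTf at −78 °C exchanges F4 into the acetal F7, and the enol ether closes onto the oxocarbenium ion (Prins-type, endo-selective) to give the endo,endo 8-methoxy furofuran acetal F8.
- Et3SiH/BF3·OEt2 removes the methoxy group to give the tris-silyl furofuran F9, and Bu4NF gives 26.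

**Step 16 (ionic reduction).** BF3 may epimerise the endo benzylic ether or the cis-dihydrobenzofuran. The fallback avoids acid, sets out from 24 and comes back at 25. The open hydroxy-ketone form of 24 is reduced with (R)-2-methyl-CBS-oxazaborolidine and BH3·SMe2 to the (S)-carbinol triol F11. Mitsunobu cyclodehydration (PPh3, DIAD, THF) then activates the primary hydroxyl of the 1,4-diol, and the benzylic hydroxyl closes the ring with retention at the benzylic carbon to give 25. The remote primary hydroxyl has no partner and is recovered on work-up.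

**Step 12 (palladium coupling with the diazoacetate).** The ortho-alkoxy aryl iodide may couple poorly or the diazo group may decompose. The fallback sets out from 18 and comes back at 20. Negishi coupling of 18 with the Reformatsky reagent BrZnCH2CO2Et (from ethyl bromoacetate and zinc; Pd(dba)2, XPhos, THF, rt, iodide before bromide) gives ethyl 2-(5-bromo-3-methoxy-2-{[3-methoxy-4-(triisopropylsilyloxy)phenyl]methoxy}phenyl)acetate F10. Diazo transfer (4-acetamidobenzenesulfonyl azide, DBU, MeCN) then gives 20.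

## Further compounds

F1 | step 8 | 3-methoxy-4-(triisopropylsilyloxy)benzaldehyde | O=Cc1ccc(O[Si](C(C)C)(C(C)C)C(C)C)c(OC)c1
F2 | step 8 | methyl (E)-3-{3-[3-methoxy-4-(triisopropylsilyloxy)phenyl]oxiran-2-yl}prop-2-enoate (racemic, epoxide cis/trans mixture) | COC(=O)/C=C/C1OC1c1ccc(O[Si](C(C)C)(C(C)C)C(C)C)c(OC)c1
F3 | step 8 | methyl cis-2-[3-methoxy-4-(triisopropylsilyloxy)phenyl]-2,3-dihydrofuran-3-carboxylate (racemic; (2S,3R) enantiomer drawn) | COc1cc([C@H]2OC=C[C@H]2C(=O)OC)ccc1O[Si](C(C)C)(C(C)C)C(C)C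
F4 | step 8 | {(2S,3S)-2-[3-methoxy-4-(triisopropylsilyloxy)phenyl]-2,3-dihydrofuran-3-yl}methanol | COc1cc([C@H]2OC=C[C@H]2CO)ccc1O[Si](C(C)C)(C(C)C)C(C)C
F5 | step 8 | tert-butyldimethylsilyl ether of 22 | Brc1cc(OC)c2c(c1)[C@@H](CO[Si](C)(C)C(C)(C)C)[C@@H](c1ccc(O[Si](C(C)C)(C(C)C)C(C)C)c(OC)c1)O2
F6 | step 8 | (2S,3S)-3-[(tert-butyldimethylsilyloxy)methyl]-7-methoxy-2-[3-methoxy-4-(triisopropylsilyloxy)phenyl]-2,3-dihydro-1-benzofuran-5-carbaldehyde | O=Cc1cc(OC)c2c(c1)[C@@H](CO[Si](C)(C)C(C)(C)C)[C@@H](c1ccc(O[Si](C(C)C)(C(C)C)C(C)C)c(OC)c1)O2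
F7 | step 8 | dimethyl acetal of F6 | COC(OC)c1cc(OC)c2c(c1)[C@@H](CO[Si](C)(C)C(C)(C)C)[C@@H](c1ccc(O[Si](C(C)C)(C(C)C)C(C)C)c(OC)c1)O2
F8 | step 8 | 8-methoxy derivative of the tris-silyl furofuran F9 (acetal carbon unassigned) | COc1cc([C@H]2OC(OC)[C@@H]3[C@H]2CO[C@@H]3c2cc(OC)c3c(c2)[C@@H](CO[Si](C)(C)C(C)(C)C)[C@@H](c2ccc(O[Si](C(C)C)(C(C)C)C(C)C)c(OC)c2)O3)ccc1O[Si](C(C)C)(C(C)C)C(C)C
F9 | step 8 | tert-butyldimethylsilyl ether of 25 (tris-silyl furofuran) | COc1cc([C@H]2OC[C@@H]3[C@H]2CO[C@@H]3c2cc(OC)c3c(c2)[C@@H](CO[Si](C)(C)C(C)(C)C)[C@@H](c2ccc(O[Si](C(C)C)(C(C)C)C(C)C)c(OC)c2)O3)ccc1O[Si](C(C)C)(C(C)C)C(C)C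
F10 | step 12 | ethyl 2-(5-bromo-3-methoxy-2-{[3-methoxy-4-(triisopropylsilyloxy)phenyl]methoxy}phenyl)acetate | CCOC(=O)Cc1cc(Br)cc(OC)c1OCc1ccc(O[Si](C(C)C)(C(C)C)C(C)C)c(OC)c1
F11 | step 16 | (S)-{(2S,3S)-3-(hydroxymethyl)-7-methoxy-2-[3-methoxy-4-(triisopropylsilyloxy)phenyl]-2,3-dihydro-1-benzofuran-5-yl}{(3S,4S,5S)-4-(hydroxymethyl)-5-[3-methoxy-4-(triisopropylsilyloxy)phenyl]oxolan-3-yl}methanol | COc1cc([C@H]2OC[C@@H]([C@H](O)c3cc(OC)c4c(c3)[C@@H](CO)[C@@H](c3ccc(O[Si](C(C)C)(C(C)C)C(C)C)c(OC)c3)O4)[C@H]2CO)ccc1O[Si](C(C)C)(C(C)C)C(C)C
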